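**Retrosynthetic overview**
1. The last move unmasks O5, O7 and O4' of a tri-O-isopropyl flavone with BCl3, which spares the ring D OMe and CO2Me.
2. Ring C (O1–C2–C3–C4–C4a–C8a) is cut at C2=C3. C3 becomes the ylide carbon of a ketophosphorane on C4a, and C2 becomes the carbonyl carbon of a 4-isopropoxybenzoate (ring B) on O1.
3. Feature exploited: O1 (on C8a) lies para to the aryl-bearing C6, with O5 and O7 on either side of C6. Ring A therefore maps onto a 4-aryl-3,5-diisopropoxyphenol with a mirror plane through the O1···C6 axis, and either of its two identical free ortho carbons can become C4a.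
4. C4 enters as an ortho-formyl group, is oxidised to CO2H after O1-aroylation, and is bonded to C3 by acylating Ph3P=CH2.
5. The phenol comes from 1,3-diisopropoxybenzene by C2-lithiation/Negishi arylation (C6–C1' bond) and sterically directed C–H borylation/oxidation (O1). Rings A, B and D are bought; ring C is the only ring formed.

Key step: step 8

Assumption: the target string carries no axial descriptor for the C6–C1' bond, so the biaryl axis is treated as stereochemically undefined. There is no stereocentre to set.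

**Route**

Step 1
Reactants: 1 1,3-diisopropoxybenzene; 2 methyl 3-iodo-4-methoxybenzoate
Product: 5 methyl 3-(2,6-diisopropoxyphenyl)-4-methoxybenzoate, via 2,6-diisopropoxyphenyllithium 3 (not isolated), via (2,6-diisopropoxyphenyl)zinc chloride 4 (not isolated)
Conditions: 1 (1.3 equiv), n-BuLi (1.25 equiv), THF, 0 °C → rt; ZnCl2 (1.4 equiv, THF), 0 °C → rt; 2 (1.0 equiv), Pd2(dba)3 (1 mol %), RuPhos (4 mol %), THF, 65 °C
Reagents that add atoms: n-BuLi, [Li]CCCC (lithium of 3 only); ZnCl2, Cl[Zn]Cl (ZnCl of 4 only)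
Why: Directed ortho-lithiation removes the C2–H flanked by both isopropoxy groups, Li→Zn exchange makes the nucleophile tolerant of the ester, and Negishi coupling with a bulky biarylphosphine on palladium is an established way to tri-ortho-substituted biaryls.

Step 2
Reactants: 5 methyl 3-(2,6-diisopropoxyphenyl)-4-methoxybenzoate
Product: 6 methyl 3-[2,6-diisopropoxy-4-(4,4,5,5-tetramethyl-1,3,2-dioxaborolan-2-yl)phenyl]-4-methoxybenzoate
Conditions: [Ir(OMe)(cod)]2 (1.5 mol %), 4,4'-di-tert-butyl-2,2'-bipyridine (3 mol %), B2pin2 (1.0 equiv), THF, 80 °C (sealed vessel); silica plug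
Reagents that add atoms: bis(pinacolato)diboron, CC1(C)OB(OC1(C)C)B1OC(C)(C)C(C)(C)O1
Why: Iridium-catalysed aromatic C–H borylation (Hartwig–Miyaura type) is sterically controlled, and the ring A C–H para to the biaryl bond is the only C–H of 5 without an ortho substituent, since every ring D C–H lies next to CO2Me, OMe or the aryl group.

Step 3
Reactants: 6 methyl 3-[2,6-diisopropoxy-4-(4,4,5,5-tetramethyl-1,3,2-dioxaborolan-2-yl)phenyl]-4-methoxybenzoate
Product: 7 methyl 3-(4-hydroxy-2,6-diisopropoxyphenyl)-4-methoxybenzoate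
Conditions: NaBO3·4H2O (3 equiv), THF/H2O (1:1), rt
Reagents that add atoms: sodium perborate, [Na+].[O-]OB=O
Why: Peroxide oxidation of an arylboronate proceeds by 1,2-aryl migration from boron to oxygen at the same carbon, and NaBO3 is mild enough to leave the methyl ester intact.

Step 4
Reactants: 7 methyl 3-(4-hydroxy-2,6-diisopropoxyphenyl)-4-methoxybenzoate
Product: 8 methyl 3-(3-formyl-4-hydroxy-2,6-diisopropoxyphenyl)-4-methoxybenzoate
Conditions: MgCl2 (anhydrous, 2 equiv), Et3N (4 equiv), (CH2O)n (6 equiv), MeCN, 80 °C; 1 M HCl work-up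
Reagents that add atoms: paraformaldehyde (as formaldehyde), C=O
Why: The magnesium-mediated ortho-formylation of phenols (Casnati–Skattebøl reaction) delivers formaldehyde inside the magnesium phenoxide to an ortho carbon only, and the two ortho carbons of 7 are equivalent by symmetry, so a single salicylaldehyde is expected.

Step 5
Reactants: 8 methyl 3-(3-formyl-4-hydroxy-2,6-diisopropoxyphenyl)-4-methoxybenzoate; 9 4-isopropoxybenzoyl chloride
Product: 10 methyl 3-{3-formyl-2,6-diisopropoxy-4-[(4-isopropoxybenzoyl)oxy]phenyl}-4-methoxybenzoate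
Conditions: 9 (1.2 equiv), Et3N (2 equiv), DMAP (10 mol %), CH2Cl2, 0 °C → rt
Reagents that add atoms: none
Why: DMAP-catalysed O-acylation of the only free hydroxyl group places ring B and the future C2 on O1.

Step 6
Reactants: 10 methyl 3-{3-formyl-2,6-diisopropoxy-4-[(4-isopropoxybenzoyl)oxy]phenyl}-4-methoxybenzoate
Product: 11 2,4-diisopropoxy-6-[(4-isopropoxybenzoyl)oxy]-3-[2-methoxy-5-(methoxycarbonyl)phenyl]benzoic acid
Conditions: NaClO2 (3 equiv), NaH2PO4 (3 equiv), 2-methyl-2-butene (20 equiv), t-BuOH/THF/H2O, 0 °C → rt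
Reagents that add atoms: sodium chlorite, [Na+].[O-]Cl=O
Why: The Pinnick oxidation converts the aldehyde into the acid in a weakly acidic buffer in which both esters are stable, and the alkene scavenger removes HOCl before it can chlorinate the remaining ring A C–H.

Step 7
Reactants: 11 2,4-diisopropoxy-6-[(4-isopropoxybenzoyl)oxy]-3-[2-methoxy-5-(methoxycarbonyl)phenyl]benzoic acid; 12 methyltriphenylphosphonium bromide
Product: 15 methyl 3-{2,6-diisopropoxy-4-[(4-isopropoxybenzoyl)oxy]-3-[(triphenyl-λ5-phosphanylidene)acetyl]phenyl}-4-methoxybenzoate, via methylenetriphenylphosphorane 13 (not isolated), via aroyl chloride 14 (not isolated)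
Conditions: (a) 11, (COCl)2 (1.3 equiv), DMF (cat.), CH2Cl2, 0 °C → rt, evaporate; (b) 12 (2.05 equiv), n-BuLi (2.0 equiv), THF, 0 °C; (c) 14 in THF added dropwise to 13, −78 → −30 °C; cold H2O work-up, short column
Reagents that add atoms: oxalyl chloride, O=C(Cl)C(=O)Cl (chlorine of 14 only)
Why: Acylation of a non-stabilised ylide by an acid chloride with transylidation (the second equivalent of 13 takes the acidic α-proton) is the standard entry to acylmethylenephosphoranes, and at −78 °C the acid chloride should far outrun the aryl and methyl esters as the electrophile.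

Step 8
Reactants: 15 methyl 3-{2,6-diisopropoxy-4-[(4-isopropoxybenzoyl)oxy]-3-[(triphenyl-λ5-phosphanylidene)acetyl]phenyl}-4-methoxybenzoate
Product: 16 methyl 3-[5,7-diisopropoxy-2-(4-isopropoxyphenyl)-4-oxo-4H-chromen-6-yl]-4-methoxybenzoate
Conditions: PhMe (0.02 M), 110 °C, Ar
Reagents that add atoms: none
Why: This is an intramolecular Wittig olefination of an ester carbonyl, in which the ylide carbon C3 of 15 adds to the carbonyl carbon (future C2) of the 4-isopropoxybenzoate held on O1 and the betaine/oxaphosphetane collapses with loss of Ph3PO to leave the C2=C3 enol-ether double bond. The closest known reaction type is the chromone and flavone synthesis from (2-acyloxyphenacylidene)triphenylphosphoranes, so known chemistry is applied here to a more crowded substrate. Ring C closes in the 6-exo-trig mode, because C3 attacks a C=O whose oxygen lies outside the new ring O1–C2–C3–C4–C4a–C8a. No stereocentre is created. The step needs the ylide to choose the aryl ester over the ring D methyl ester, which the ortho relationship secures because only this carbonyl can be reached through a six-membered transition state, while dilution holds back intermolecular acyl transfer. The regiochemistry cannot drift, since O5 and O7 remain alkylated and only O1 can become the ring oxygen, and extrusion of Ph3PO is irreversible in this neutral medium.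

Step 9
Reactants: 16 methyl 3-[5,7-diisopropoxy-2-(4-isopropoxyphenyl)-4-oxo-4H-chromen-6-yl]-4-methoxybenzoate
Product: 17 methyl 3-[5,7-dihydroxy-2-(4-hydroxyphenyl)-4-oxo-4H-chromen-6-yl]-4-methoxybenzoate (target)
Conditions: BCl3 (1 M in CH2Cl2, 8 equiv), CH2Cl2, −78 → 0 °C; H2O quench
Reagents that add atoms: none
Why: Lewis-acid ether cleavage with BCl3 removes the secondary isopropyl groups as 2-chloropropane much faster than it attacks an unchelated aryl methyl ether or a methyl ester, and the ring D OMe is para to its ester and so has no neighbouring carbonyl to assist its loss.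

**Compound list**
1 | 1,3-diisopropoxybenzene | CC(C)Oc1cccc(OC(C)C)c1 | starting material
2 | methyl 3-iodo-4-methoxybenzoate | COC(=O)c1ccc(OC)c(I)c1 | starting material
3 | 2,6-diisopropoxyphenyllithium | [Li]c1c(OC(C)C)cccc1OC(C)C | intermediate
4 | (2,6-diisopropoxyphenyl)zinc chloride | Cl[Zn]c1c(OC(C)C)cccc1OC(C)C | intermediate
5 | methyl 3-(2,6-diisopropoxyphenyl)-4-methoxybenzoate | COC(=O)c1ccc(OC)c(-c2c(OC(C)C)cccc2OC(C)C)c1 | intermediate
6 | methyl 3-[2,6-diisopropoxy-4-(4,4,5,5-tetramethyl-1,3,2-dioxaborolan-2-yl)phenyl]-4-methoxybenzoate | COC(=O)c1ccc(OC)c(-c2c(OC(C)C)cc(B3OC(C)(C)C(C)(C)O3)cc2OC(C)C)c1 | intermediate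
7 | methyl 3-(4-hydroxy-2,6-diisopropoxyphenyl)-4-methoxybenzoate | COC(=O)c1ccc(OC)c(-c2c(OC(C)C)cc(O)cc2OC(C)C)c1 | intermediate
8 | methyl 3-(3-formyl-4-hydroxy-2,6-diisopropoxyphenyl)-4-methoxybenzoate | COC(=O)c1ccc(OC)c(-c2c(OC(C)C)cc(O)c(C=O)c2OC(C)C)c1 | intermediate
9 | 4-isopropoxybenzoyl chloride | CC(C)Oc1ccc(C(=O)Cl)cc1 | starting material
10 | methyl 3-{3-formyl-2,6-diisopropoxy-4-[(4-isopropoxybenzoyl)oxy]phenyl}-4-methoxybenzoate | COC(=O)c1ccc(OC)c(-c2c(OC(C)C)cc(OC(=O)c3ccc(OC(C)C)cc3)c(C=O)c2OC(C)C)c1 | intermediate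
11 | 2,4-diisopropoxy-6-[(4-isopropoxybenzoyl)oxy]-3-[2-methoxy-5-(methoxycarbonyl)phenyl]benzoic acid | COC(=O)c1ccc(OC)c(-c2c(OC(C)C)cc(OC(=O)c3ccc(OC(C)C)cc3)c(C(=O)O)c2OC(C)C)c1 | intermediate
12 | methyltriphenylphosphonium bromide | C[P+](c1ccccc1)(c1ccccc1)c1ccccc1.[Br-] | starting material
13 | methylenetriphenylphosphorane | C=P(c1ccccc1)(c1ccccc1)c1ccccc1 | intermediate
14 | 2,4-diisopropoxy-6-[(4-isopropoxybenzoyl)oxy]-3-[2-methoxy-5-(methoxycarbonyl)phenyl]benzoyl chloride | COC(=O)c1ccc(OC)c(-c2c(OC(C)C)cc(OC(=O)c3ccc(OC(C)C)cc3)c(C(=O)Cl)c2OC(C)C)c1 | intermediate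
15 | methyl 3-{2,6-diisopropoxy-4-[(4-isopropoxybenzoyl)oxy]-3-[(triphenyl-λ5-phosphanylidene)acetyl]phenyl}-4-methoxybenzoate | COC(=O)c1ccc(OC)c(-c2c(OC(C)C)cc(OC(=O)c3ccc(OC(C)C)cc3)c(C(=O)C=P(c3ccccc3)(c3ccccc3)c3ccccc3)c2OC(C)C)c1 | intermediate
16 | methyl 3-[5,7-diisopropoxy-2-(4-isopropoxyphenyl)-4-oxo-4H-chromen-6-yl]-4-methoxybenzoate | COC(=O)c1ccc(OC)c(-c2c(OC(C)C)cc3oc(-c4ccc(OC(C)C)cc4)cc(=O)c3c2OC(C)C)c1 | intermediate
17 | methyl 3-[5,7-dihydroxy-2-(4-hydroxyphenyl)-4-oxo-4H-chromen-6-yl]-4-methoxybenzoate | COC(=O)c1ccc(OC)c(-c2c(O)cc3oc(-c4ccc(O)cc4)cc(=O)c3c2O)c1 | target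

**Totals and risks**
Total step count: 9. Longest linear sequence: 9 steps (1 → 17).

The three steps most likely to fail:

(1) Step 8.
- Risk: the closure may stall, because a 4-alkoxybenzoate carbonyl is a weak electrophile and the ylide is crowded by the O5 isopropyl group. Long heating could then favour aroyl migration from O1 to C3 or intermolecular acyl transfer.
- Fallback: ring C is closed at O1–C2 instead, by carbonylative Sonogashira annulation. It sets out from phenol 7.
- Compound 7 is mono-iodinated at one of its two equivalent ortho carbons (NIS, MeCN, 0 °C) to give methyl 3-(4-hydroxy-3-iodo-2,6-diisopropoxyphenyl)-4-methoxybenzoate F1.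
- F1, 1-ethynyl-4-isopropoxybenzene and CO (PdCl2(dppf), Et2NH, 80–120 °C) should pass through methyl 3-{4-hydroxy-2,6-diisopropoxy-3-[3-(4-isopropoxyphenyl)prop-2-ynoyl]phenyl}-4-methoxybenzoate F2.
- The secondary amine steers F2 to 6-endo closure, and the sequence comes back to the route at flavone 16.

(2) Step 7.
- Risk: the basic, nucleophilic ylide may attack the O1 aroyl ester, or acylation at the doubly ortho-substituted acid chloride may be so slow that double acylation of the product ylide competes.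
- Fallback: the phosphorus is introduced by alkylating PPh3, so no non-stabilised ylide is used. It sets out from acid chloride 14.
- TMSCHN2 and Et3N (MeCN/THF, 0 °C) should give methyl 3-{3-(diazoacetyl)-2,6-diisopropoxy-4-[(4-isopropoxybenzoyl)oxy]phenyl}-4-methoxybenzoate F3.
- Aqueous HBr (48 %, THF, 0 °C) converts F3 into methyl 3-{3-(bromoacetyl)-2,6-diisopropoxy-4-[(4-isopropoxybenzoyl)oxy]phenyl}-4-methoxybenzoate F4.
- PPh3 (toluene, rt) gives (2-{2,4-diisopropoxy-6-[(4-isopropoxybenzoyl)oxy]-3-[2-methoxy-5-(methoxycarbonyl)phenyl]phenyl}-2-oxoethyl)triphenylphosphonium bromide F5.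
- Aqueous Na2CO3/CH2Cl2 deprotonates F5, and the sequence comes back to the route at phosphorane 15.

(3) Step 1.
- Risk: transmetalation and reductive elimination at the crowded palladium centre may be slow, so that homocoupling and protodemetalation of the arylzinc take over.
- Fallback: the polarity is reversed and a Suzuki–Miyaura coupling is used. It sets out from aryllithium 3.
- Compound 3 is quenched with I2 (THF, −78 °C) to give 2-iodo-1,3-diisopropoxybenzene F6.
- F6 is coupled with commercial [2-methoxy-5-(methoxycarbonyl)phenyl]boronic acid (Pd(OAc)2, SPhos, K3PO4, toluene/H2O, 90 °C). This avoids a 2,6-dialkoxyarylboron species prone to protodeboronation.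
- The sequence comes back to the route at biaryl 5.

**Further compounds**
F1 | step 8 | methyl 3-(4-hydroxy-3-iodo-2,6-diisopropoxyphenyl)-4-methoxybenzoate | COC(=O)c1ccc(OC)c(-c2c(OC(C)C)cc(O)c(I)c2OC(C)C)c1
F2 | step 8 | methyl 3-{4-hydroxy-2,6-diisopropoxy-3-[3-(4-isopropoxyphenyl)prop-2-ynoyl]phenyl}-4-methoxybenzoate | COC(=O)c1ccc(OC)c(-c2c(OC(C)C)cc(O)c(C(=O)C#Cc3ccc(OC(C)C)cc3)c2OC(C)C)c1
F3 | step 7 | methyl 3-{3-(diazoacetyl)-2,6-diisopropoxy-4-[(4-isopropoxybenzoyl)oxy]phenyl}-4-methoxybenzoate | COC(=O)c1ccc(OC)c(-c2c(OC(C)C)cc(OC(=O)c3ccc(OC(C)C)cc3)c(C(=O)C=[N+]=[N-])c2OC(C)C)c1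
F4 | step 7 | methyl 3-{3-(bromoacetyl)-2,6-diisopropoxy-4-[(4-isopropoxybenzoyl)oxy]phenyl}-4-methoxybenzoate | COC(=O)c1ccc(OC)c(-c2c(OC(C)C)cc(OC(=O)c3ccc(OC(C)C)cc3)c(C(=O)CBr)c2OC(C)C)c1
F5 | step 7 | (2-{2,4-diisopropoxy-6-[(4-isopropoxybenzoyl)oxy]-3-[2-methoxy-5-(methoxycarbonyl)phenyl]phenyl}-2-oxoethyl)triphenylphosphonium bromide | COC(=O)c1ccc(OC)c(-c2c(OC(C)C)cc(OC(=O)c3ccc(OC(C)C)cc3)c(C(=O)C[P+](c3ccccc3)(c3ccccc3)c3ccccc3)c2OC(C)C)c1.[Br-]
F6 | step 1 | 2-iodo-1,3-diisopropoxybenzene | CC(C)Oc1cccc(OC(C)C)c1I
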